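**Retrosynthetic overview**

- The strategy rests on ring C of the flavonol (O1, C2, C3, C4, C4a, C8a): without C3 it is the furan ring of a 2-aryl-3-oxybenzofuran, so C3 is put in last as a carbene carbon between C2 and the carbon that becomes C4.
- Target ⇐ acid removal of three MOM ethers ⇐ C3–Br to C3–OH by borylation and oxidation ⇐ 3-bromoflavone ⇐ dibromocarbene insertion into a 2-aryl-3-silyloxybenzofuran.
- Benzofuran ⇐ acylation of a benzylic carbanion by an ortho ester (furan C2–C3 bond), enolate trapped on oxygen with silicon ⇐ aryl bromide by Br/Li exchange and ClCO2Me.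
- Aryl bromide ⇐ 3-hydroxy-4,5-dimethoxybenzaldehyde by ortho-bromination, O-alkylation with the ring B benzyl bromide (from methyl 3,5-dihydroxy-4-methoxybenzoate), Baeyer–Villiger oxidation and MOM protection.
- Ring order: rings A and B are bought, the furan ring is closed in step 9 and expanded to the pyranone ring C in step 10.

Key step: step 10

Remark on the chemistry: all three phenols that must end free are carried as methoxymethyl (MOM) ethers. A benzyl ether on the ring A oxygen ortho to the ester would offer a second ArO–CH2–Ar site for the base-mediated ring closure of step 9. With MOM groups the only benzylic C–H in 12 is the one that must react, and one acid step frees the target. The target is achiral; 16 is racemic and transient.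

**Route**

Step 1
Reactants: 1 methyl 3,5-dihydroxy-4-methoxybenzoate
Product: 2 methyl 4-methoxy-3,5-bis(methoxymethoxy)benzoate
Conditions: MOMCl, iPr2NEt, CH2Cl2, 0 °C to rt
Reagents that add atoms: chloromethyl methyl ether (MOMCl), COCCl
Why: O-alkylation of both phenols by the reactive α-chloro ether (Williamson-type acetal formation) should proceed cleanly, and the ester is inert to the hindered amine base.

Step 2
Reactants: 2 methyl 4-methoxy-3,5-bis(methoxymethoxy)benzoate
Product: 3 [4-methoxy-3,5-bis(methoxymethoxy)phenyl]methanol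
Conditions: LiAlH4, THF, 0 °C
Reagents that add atoms: none
Why: hydride reduction of the ester to the primary benzylic alcohol; MOM acetals are stable to hydride and to the basic work-up.

Step 3
Reactants: 3 [4-methoxy-3,5-bis(methoxymethoxy)phenyl]methanol
Product: 4 5-(bromomethyl)-2-methoxy-1,3-bis(methoxymethoxy)benzene
Conditions: CBr4, PPh3, CH2Cl2, 0 °C
Reagents that add atoms: carbon tetrabromide, BrC(Br)(Br)Br
Why: the Appel reaction converts the benzylic alcohol into the bromide under neutral, acid-free conditions, so the acetals should survive; the bromide is used without storage.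

Step 4
Reactants: 5 3-hydroxy-4,5-dimethoxybenzaldehyde
Product: 6 2-bromo-3-hydroxy-4,5-dimethoxybenzaldehyde
Conditions: Br2 (1.0 equiv), NaOAc, AcOH, rt
Reagents that add atoms: bromine, BrBr
Why: electrophilic aromatic bromination is expected at C2, ortho to the free hydroxyl and para to the 5-methoxy group, the same ortho-to-hydroxyl preference known for isovanillin; this fixes the carbon that later carries the C4 carbonyl.

Step 5
Reactants: 6 2-bromo-3-hydroxy-4,5-dimethoxybenzaldehyde; 4 5-(bromomethyl)-2-methoxy-1,3-bis(methoxymethoxy)benzene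
Product: 7 2-bromo-4,5-dimethoxy-3-{[4-methoxy-3,5-bis(methoxymethoxy)phenyl]methoxy}benzaldehyde
Conditions: K2CO3, DMF, rt
Reagents that add atoms: none
Why: Williamson ether synthesis of an acidified ortho-bromophenoxide with a reactive benzylic bromide; this oxygen becomes O1 and the benzylic carbon becomes C2 of the flavonol.

Step 6
Reactants: 7 2-bromo-4,5-dimethoxy-3-{[4-methoxy-3,5-bis(methoxymethoxy)phenyl]methoxy}benzaldehyde
Product: 9 2-bromo-4,5-dimethoxy-3-{[4-methoxy-3,5-bis(methoxymethoxy)phenyl]methoxy}phenol, via aryl formate 8 (not isolated)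
Conditions: mCPBA, NaHCO3, CH2Cl2, 0 °C to rt; then K2CO3, MeOH, rt
Reagents that add atoms: 3-chloroperoxybenzoic acid (mCPBA), OOC(=O)c1cccc(Cl)c1
Why: Baeyer–Villiger (Dakin-type) oxidation, in which the electron-rich aryl group with its para methoxy donor migrates in preference to hydrogen, followed by methanolysis of the formate to the phenol that becomes the C5 oxygen.

Step 7
Reactants: 9 2-bromo-4,5-dimethoxy-3-{[4-methoxy-3,5-bis(methoxymethoxy)phenyl]methoxy}phenol
Product: 10 2-bromo-4,5-dimethoxy-1-(methoxymethoxy)-3-{[4-methoxy-3,5-bis(methoxymethoxy)phenyl]methoxy}benzene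
Conditions: MOMCl, iPr2NEt, CH2Cl2, 0 °C to rt
Reagents that add atoms: chloromethyl methyl ether (MOMCl), COCCl
Why: standard MOM protection of the new phenol, giving an oxygen substituent that has no benzylic C–H and is removed by acid at the end.

Step 8
Reactants: 10 2-bromo-4,5-dimethoxy-1-(methoxymethoxy)-3-{[4-methoxy-3,5-bis(methoxymethoxy)phenyl]methoxy}benzene
Product: 12 methyl 3,4-dimethoxy-6-(methoxymethoxy)-2-{[4-methoxy-3,5-bis(methoxymethoxy)phenyl]methoxy}benzoate, via aryllithium 11 (not isolated)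
Conditions: n-BuLi, THF, -78 °C; then ClCO2Me (excess), -78 °C to 0 °C
Reagents that add atoms: methyl chloroformate, COC(=O)Cl
Why: bromine–lithium exchange is much faster than any deprotonation at -78 °C and places the carbanion exactly at the brominated carbon, and acylation of this hindered aryllithium by the chloroformate should stop at the ester.

Step 9
Reactants: 12 methyl 3,4-dimethoxy-6-(methoxymethoxy)-2-{[4-methoxy-3,5-bis(methoxymethoxy)phenyl]methoxy}benzoate
Product: 14 tert-butyl({6,7-dimethoxy-4-(methoxymethoxy)-2-[4-methoxy-3,5-bis(methoxymethoxy)phenyl]-1-benzofuran-3-yl}oxy)dimethylsilane, via lithium benzofuran-3-olate 13 (not isolated)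
Conditions: LiN(iPr)2 (2.5 equiv), THF, -78 °C to 0 °C; then TBSCl, DMPU, -78 °C to rt; handled under argon
Reagents that add atoms: tert-butyldimethylsilyl chloride (TBSCl), CC(C)(C)[Si](C)(C)Cl
Why: the amide base removes a proton from the only benzylic CH2 (α to the aryloxy oxygen and held close by the ester carbonyl), the carbanion acylates the ester in a 5-exo-trig Dieckmann-type closure with loss of methoxide, a second deprotonation gives the aromatic 3-olate, and this is silylated on oxygen.

Step 10
Reactants: 14 tert-butyl({6,7-dimethoxy-4-(methoxymethoxy)-2-[4-methoxy-3,5-bis(methoxymethoxy)phenyl]-1-benzofuran-3-yl}oxy)dimethylsilane; 15 bromoform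
Product: 18 3-bromo-7,8-dimethoxy-5-(methoxymethoxy)-2-[4-methoxy-3,5-bis(methoxymethoxy)phenyl]-4H-chromen-4-one, via dibromocyclopropane 16 (not isolated), via silyloxybenzopyrylium bromide 17 (not isolated)
Conditions: CHBr3, KOtBu, hexane–toluene, -30 °C to rt
Reagents that add atoms: bromoform, BrC(Br)Br
Why: Proposed new method: dibromocarbene, made by α-elimination from 15 with KOtBu, should add in a [2+1] cheletropic step to the furan C2=C3 bond of 14 and close the cis-fused dibromocyclopropane 16; the bromine syn to the five-membered ring then ionises in a disrotatory two-electron electrocyclic opening that breaks the old C2–C3 bond, so the six-membered ring arises by ring expansion (not by a Baldwin-type closure) as the aromatic 4-silyloxybenzopyrylium bromide 17, and bromide or tert-butoxide removes the silyl group to leave the C4 carbonyl of 18. The closest known reactions are the dihalocarbene homologation of cyclic silyl enol ethers to 2-halo-enones, the Parham ring expansion of indenes to 2-halonaphthalenes and the Ciamician–Dennstedt conversion of indoles into 3-haloquinolines. The new skeletal bonds are C2–C3 and C3–C4 of ring C, the carbene carbon becoming C3 and keeping one bromine as the handle for the C3 oxygen. No stereocentre remains: the two in 16 are fixed cis by the ring fusion and vanish on opening. The step needs site selectivity (carbene at the furan double bond, not at the alkoxyarene rings or the acetal C–H bonds) and cleavage of the internal cyclopropane bond; both should follow from the two oxygen donors on that bond (O1 on C2, the silyloxy group on the other carbon), which make it the most nucleophilic alkene in 14 and stabilise the opening cation as a pyrylium ion.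

Step 11
Reactants: 18 3-bromo-7,8-dimethoxy-5-(methoxymethoxy)-2-[4-methoxy-3,5-bis(methoxymethoxy)phenyl]-4H-chromen-4-one
Product: 20 3-hydroxy-7,8-dimethoxy-5-(methoxymethoxy)-2-[4-methoxy-3,5-bis(methoxymethoxy)phenyl]-4H-chromen-4-one, via pinacol boronate 19 (not isolated)
Conditions: B2pin2, Pd(dppf)Cl2, KOAc, 1,4-dioxane, 85 °C; then NaBO3·4H2O, THF–H2O, rt
Reagents that add atoms: sodium perborate, [Na+].[O-]OB=O (oxygen of the 3-hydroxyl); bis(pinacolato)diboron, CC1(C)OB(OC1(C)C)B1OC(C)(C)C(C)(C)O1 (boryl group of 19 only)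
Why: Miyaura borylation (oxidative addition of zerovalent palladium into the C3–Br bond, acetate-assisted transmetalation with B2pin2, reductive elimination) followed by perborate oxidation of the C–B bond through a 1,2-shift of C3 from boron to oxygen should give the flavonol hydroxyl under mild, weakly basic conditions.

Step 12
Reactants: 20 3-hydroxy-7,8-dimethoxy-5-(methoxymethoxy)-2-[4-methoxy-3,5-bis(methoxymethoxy)phenyl]-4H-chromen-4-one
Product: 21 2-(3,5-dihydroxy-4-methoxyphenyl)-3,5-dihydroxy-7,8-dimethoxy-4H-chromen-4-one (CNP0165950.0)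
Conditions: HCl (3 M aq.), MeOH, 50 °C
Reagents that add atoms: none
Why: acid-catalysed acetal exchange with methanol removes the three MOM groups as dimethoxymethane, while the aryl methyl ethers and the pyranone are stable to dilute protic acid.

**Compound list**

1 | methyl 3,5-dihydroxy-4-methoxybenzoate | COC(=O)c1cc(O)c(OC)c(O)c1 | starting material
2 | methyl 4-methoxy-3,5-bis(methoxymethoxy)benzoate | COC(=O)c1cc(OCOC)c(OC)c(OCOC)c1 | intermediate
3 | [4-methoxy-3,5-bis(methoxymethoxy)phenyl]methanol | OCc1cc(OCOC)c(OC)c(OCOC)c1 | intermediate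
4 | 5-(bromomethyl)-2-methoxy-1,3-bis(methoxymethoxy)benzene | BrCc1cc(OCOC)c(OC)c(OCOC)c1 | intermediate
5 | 3-hydroxy-4,5-dimethoxybenzaldehyde | COc1cc(C=O)cc(O)c1OC | starting material
6 | 2-bromo-3-hydroxy-4,5-dimethoxybenzaldehyde | COc1cc(C=O)c(Br)c(O)c1OC | intermediate
7 | 2-bromo-4,5-dimethoxy-3-{[4-methoxy-3,5-bis(methoxymethoxy)phenyl]methoxy}benzaldehyde | COc1cc(C=O)c(Br)c(OCc2cc(OCOC)c(OC)c(OCOC)c2)c1OC | intermediate
8 | 2-bromo-4,5-dimethoxy-3-{[4-methoxy-3,5-bis(methoxymethoxy)phenyl]methoxy}phenyl formate | COc1cc(OC=O)c(Br)c(OCc2cc(OCOC)c(OC)c(OCOC)c2)c1OC | intermediate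
9 | 2-bromo-4,5-dimethoxy-3-{[4-methoxy-3,5-bis(methoxymethoxy)phenyl]methoxy}phenol | COc1cc(O)c(Br)c(OCc2cc(OCOC)c(OC)c(OCOC)c2)c1OC | intermediate
10 | 2-bromo-4,5-dimethoxy-1-(methoxymethoxy)-3-{[4-methoxy-3,5-bis(methoxymethoxy)phenyl]methoxy}benzene | COCOc1cc(OC)c(OC)c(OCc2cc(OCOC)c(OC)c(OCOC)c2)c1Br | intermediate
11 | [3,4-dimethoxy-6-(methoxymethoxy)-2-{[4-methoxy-3,5-bis(methoxymethoxy)phenyl]methoxy}phenyl]lithium | [Li]c1c(OCOC)cc(OC)c(OC)c1OCc1cc(OCOC)c(OC)c(OCOC)c1 | intermediate
12 | methyl 3,4-dimethoxy-6-(methoxymethoxy)-2-{[4-methoxy-3,5-bis(methoxymethoxy)phenyl]methoxy}benzoate | COC(=O)c1c(OCOC)cc(OC)c(OC)c1OCc1cc(OCOC)c(OC)c(OCOC)c1 | intermediate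
13 | lithium 6,7-dimethoxy-4-(methoxymethoxy)-2-[4-methoxy-3,5-bis(methoxymethoxy)phenyl]-1-benzofuran-3-olate | [Li+].[O-]c1c(-c2cc(OCOC)c(OC)c(OCOC)c2)oc2c(OC)c(OC)cc(OCOC)c12 | intermediate
14 | tert-butyl({6,7-dimethoxy-4-(methoxymethoxy)-2-[4-methoxy-3,5-bis(methoxymethoxy)phenyl]-1-benzofuran-3-yl}oxy)dimethylsilane | COCOc1cc(OC)c(OC)c2oc(-c3cc(OCOC)c(OC)c(OCOC)c3)c(O[Si](C)(C)C(C)(C)C)c12 | intermediate
15 | bromoform | BrC(Br)Br | starting material
16 | tert-butyl({1,1-dibromo-3,4-dimethoxy-6-(methoxymethoxy)-1a-[4-methoxy-3,5-bis(methoxymethoxy)phenyl]-1,1a-dihydro-6bH-cyclopropa[b][1]benzofuran-6b-yl}oxy)dimethylsilane (cis-fused, racemic; one enantiomer drawn) | COCOc1cc(OC)c(OC)c2O[C@@]3(c4cc(OCOC)c(OC)c(OCOC)c4)C(Br)(Br)[C@@]3(O[Si](C)(C)C(C)(C)C)c12 | intermediate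
17 | 3-bromo-4-[(tert-butyldimethylsilyl)oxy]-7,8-dimethoxy-5-(methoxymethoxy)-2-[4-methoxy-3,5-bis(methoxymethoxy)phenyl]chromenylium bromide | COCOc1cc(OC)c(OC)c2[o+]c(-c3cc(OCOC)c(OC)c(OCOC)c3)c(Br)c(O[Si](C)(C)C(C)(C)C)c12.[Br-] | intermediate
18 | 3-bromo-7,8-dimethoxy-5-(methoxymethoxy)-2-[4-methoxy-3,5-bis(methoxymethoxy)phenyl]-4H-chromen-4-one | COCOc1cc(OC)c(OC)c2oc(-c3cc(OCOC)c(OC)c(OCOC)c3)c(Br)c(=O)c12 | intermediate
19 | 7,8-dimethoxy-5-(methoxymethoxy)-2-[4-methoxy-3,5-bis(methoxymethoxy)phenyl]-3-(4,4,5,5-tetramethyl-1,3,2-dioxaborolan-2-yl)-4H-chromen-4-one | COCOc1cc(OC)c(OC)c2oc(-c3cc(OCOC)c(OC)c(OCOC)c3)c(B3OC(C)(C)C(C)(C)O3)c(=O)c12 | intermediate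
20 | 3-hydroxy-7,8-dimethoxy-5-(methoxymethoxy)-2-[4-methoxy-3,5-bis(methoxymethoxy)phenyl]-4H-chromen-4-one | COCOc1cc(OC)c(OC)c2oc(-c3cc(OCOC)c(OC)c(OCOC)c3)c(O)c(=O)c12 | intermediate
21 | 2-(3,5-dihydroxy-4-methoxyphenyl)-3,5-dihydroxy-7,8-dimethoxy-4H-chromen-4-one | COc1cc(O)c2c(=O)c(O)c(-c3cc(O)c(OC)c(O)c3)oc2c1OC | target

**Step count**

Total: 12 steps. Longest linear sequence: 11 steps (steps 1–3, then 5–12, from methyl 3,5-dihydroxy-4-methoxybenzoate); the ring A branch from 3-hydroxy-4,5-dimethoxybenzaldehyde runs 9 steps (4–12).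

**Steps most likely to fail**

Step 10 (proposed new method). The alkoxide may strip the silyl group from 14 before the carbene arrives, and the free enolate may then be attacked at carbon without ring expansion. The carbene may also insert into acetal C–H bonds, or the cyclopropane may collapse in another direction.

The fallback sets out from 14 and rejoins at 20, bypassing 18 and step 11. Ozonolysis of the enol ether bond (O3, CH2Cl2, -78 °C; then Me2S) should cut the furan C2=C3 bond and give tert-butyldimethylsilyl 3,4-dimethoxy-6-(methoxymethoxy)-2-{[4-methoxy-3,5-bis(methoxymethoxy)benzoyl]oxy}benzoate F1. With Ph3P=CHSiMe3 in refluxing THF the silyl ester should acylate the ylide to give 5,6-dimethoxy-3-(methoxymethoxy)-2-[(triphenylphosphoranylidene)acetyl]phenyl 4-methoxy-3,5-bis(methoxymethoxy)benzoate F2. This closes by intramolecular Wittig olefination of the aryl ester carbonyl, as known for silyl esters of O-aroylsalicylic acids, to the flavone 7,8-dimethoxy-5-(methoxymethoxy)-2-[4-methoxy-3,5-bis(methoxymethoxy)phenyl]-4H-chromen-4-one F3. Dimethyldioxirane in acetone–CH2Cl2 at 0 °C should then give 2,3-epoxy-7,8-dimethoxy-5-(methoxymethoxy)-2-[4-methoxy-3,5-bis(methoxymethoxy)phenyl]-2,3-dihydro-4H-chromen-4-one F4, which opens with a trace of TsOH to the 3-hydroxyflavone 20.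

Step 9. Benzylic deprotonation may be slow, the α-aryloxy carbanion may undergo [1,2]-Wittig rearrangement, the base may attack the ester, or the enolate may be silylated on carbon.

The fallback sets out from 10 and rejoins at 14. Bromine–lithium exchange (n-BuLi, THF, -78 °C) and quench with ClC(=O)NEt2 should give N,N-diethyl-3,4-dimethoxy-6-(methoxymethoxy)-2-{[4-methoxy-3,5-bis(methoxymethoxy)phenyl]methoxy}benzamide F5. The amide resists attack by the base and directs LiN(iPr)2 to the neighbouring benzylic CH2 (THF, 0 °C to rt). Cyclisation and aqueous work-up should give 6,7-dimethoxy-4-(methoxymethoxy)-2-[4-methoxy-3,5-bis(methoxymethoxy)phenyl]-1-benzofuran-3(2H)-one F6 (racemic). Separate O-silylation (TBSCl, imidazole, DMF) then gives 14.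

Step 11. The hindered C3 boronate may undergo protodeboronation, the bromide may be reduced under the borylation conditions, and the pyranone may open or the flavonol be over-oxidised in basic peroxide.

The fallback sets out from 18 and rejoins at 20. Coupling of 18 with (E)-benzaldoxime as a hydroxide surrogate (Pd2(dba)3, tBuBrettPhos, Cs2CO3, DMF, 80 °C; oxidative addition of zerovalent palladium, C–O reductive elimination) should give (E)-benzaldehyde O-{7,8-dimethoxy-5-(methoxymethoxy)-2-[4-methoxy-3,5-bis(methoxymethoxy)phenyl]-4-oxo-4H-chromen-3-yl}oxime F7. Under the carbonate base this loses benzonitrile in the same flask and gives 20 after work-up, without a boron intermediate or peroxide.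

**Further compounds**

F1 | step 10 | tert-butyldimethylsilyl 3,4-dimethoxy-6-(methoxymethoxy)-2-{[4-methoxy-3,5-bis(methoxymethoxy)benzoyl]oxy}benzoate | COCOc1cc(OC)c(OC)c(OC(=O)c2cc(OCOC)c(OC)c(OCOC)c2)c1C(=O)O[Si](C)(C)C(C)(C)C
F2 | step 10 | 5,6-dimethoxy-3-(methoxymethoxy)-2-[(triphenylphosphoranylidene)acetyl]phenyl 4-methoxy-3,5-bis(methoxymethoxy)benzoate | COCOc1cc(OC)c(OC)c(OC(=O)c2cc(OCOC)c(OC)c(OCOC)c2)c1C(=O)C=P(c1ccccc1)(c1ccccc1)c1ccccc1
F3 | step 10 | 7,8-dimethoxy-5-(methoxymethoxy)-2-[4-methoxy-3,5-bis(methoxymethoxy)phenyl]-4H-chromen-4-one | COCOc1cc(OC)c(OC)c2oc(-c3cc(OCOC)c(OC)c(OCOC)c3)cc(=O)c12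
F4 | step 10 | 2,3-epoxy-7,8-dimethoxy-5-(methoxymethoxy)-2-[4-methoxy-3,5-bis(methoxymethoxy)phenyl]-2,3-dihydro-4H-chromen-4-one (racemic; one enantiomer drawn) | COCOc1cc(OC)c(OC)c2O[C@@]3(c4cc(OCOC)c(OC)c(OCOC)c4)O[C@H]3C(=O)c12
F5 | step 9 | N,N-diethyl-3,4-dimethoxy-6-(methoxymethoxy)-2-{[4-methoxy-3,5-bis(methoxymethoxy)phenyl]methoxy}benzamide | CCN(CC)C(=O)c1c(OCOC)cc(OC)c(OC)c1OCc1cc(OCOC)c(OC)c(OCOC)c1
F6 | step 9 | 6,7-dimethoxy-4-(methoxymethoxy)-2-[4-methoxy-3,5-bis(methoxymethoxy)phenyl]-1-benzofuran-3(2H)-one (racemic) | COCOc1cc(OC)c(OC)c2OC(c3cc(OCOC)c(OC)c(OCOC)c3)C(=O)c12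
F7 | step 11 | (E)-benzaldehyde O-{7,8-dimethoxy-5-(methoxymethoxy)-2-[4-methoxy-3,5-bis(methoxymethoxy)phenyl]-4-oxo-4H-chromen-3-yl}oxime | COCOc1cc(OC)c(OC)c2oc(-c3cc(OCOC)c(OC)c(OCOC)c3)c(O/N=C/c3ccccc3)c(=O)c12
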